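**Retrosynthetic overview**

1. Target 20 ⇒ 18: both dihydropyran rings are closed last, by intramolecular alkoxide addition–elimination at the methoxy-bearing ring carbon (C–O bond to the ring; the carbinol carbon is untouched), followed by removal of the SEM groups.
2. 18 ⇒ 16 + 2 × 8 (key C–C bonds, both made in one pot): each ring–CH2 bond is formed with reversed polarity at both carbons. The chain carbon β to the carbinol is the donor (a homoenolate equivalent at the alcohol oxidation level, from anti-selective hydroboration of 16, which also sets the methyl stereocentre). The ring carbon α to the C4 oxygen function is the acceptor (α-bromo compound, an enolonium equivalent). The natural-polarity union would be tropolone C–H plus enone (Michael).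
3. 8 ⇒ 1: the seven-membered rings are made first, by Birch reduction and dibromocarbene ring expansion of 2-methylanisole, then dihydroxylation and oxidation to the tropolone.
4. 16 ⇒ 9 + 11 + 14: two catalyst-controlled alkynylations of a butadiyne set both carbinol centres; trans-reduction gives the (E,E)-diene.
5. Ring order: two cycloheptatrienone rings (steps 2–4), then two pyran rings (step 12).

Assumption: (S,S)-ProPhenol/Me2Zn is taken to deliver the alkyne to the Si face of both enals (R carbinols in 12 and 15); if the sense is the reverse, the (R,R) ligand is used in steps 7 and 9.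

**Route**

Step 1
Reactants: 1 2-methylanisole
Product: 2 1-methoxy-2-methylcyclohexa-1,4-diene
Conditions: Li, NH3 (l), t-BuOH, THF, −78 → −33 °C
Reagents that add atoms: none
Why: Birch reduction of an alkyl anisole leaves both donor substituents (OMe, Me) on one residual double bond, giving the 2,5-dihydro isomer with a tetrasubstituted enol ether and an isolated cis-alkene.

Step 2
Reactants: 2 1-methoxy-2-methylcyclohexa-1,4-diene
Product: 4 1-bromo-7,7-dimethoxy-2-methylcyclohepta-1,4-diene, via dibromocyclopropane 3 (not isolated)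
Conditions: CHBr3, KOt-Bu, pentane, −20 → 0 °C; then MeOH, K2CO3, 45 °C
Reagents that add atoms: bromoform (BrC(Br)Br), methanol (CO)
Why: Electrophilic dibromocarbene adds to the electron-rich tetrasubstituted enol ether in preference to the isolated alkene, and the alkoxy-dibromocyclopropane 3 ionises (bromide loss, disrotatory opening) to a 2-bromoallyl oxocarbenium ion that methanol traps at the oxygen-bearing carbon, a one-carbon ring expansion of the alkoxy-gem-dihalocyclopropane type.

Step 3
Reactants: 4 1-bromo-7,7-dimethoxy-2-methylcyclohepta-1,4-diene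
Product: 5 rac-(1R,2S)-5-bromo-6,6-dimethoxy-4-methylcyclohept-4-ene-1,2-diol (cis-diol)
Conditions: OsO4 (2 mol %), NMO, acetone/H2O, 0 °C → rt
Reagents that add atoms: N-methylmorpholine N-oxide (C[N+]1([O-])CCOCC1), water (O)
Why: Upjohn dihydroxylation is chemoselective for the cis-disubstituted alkene over the hindered, electron-poor tetrasubstituted bromoalkene; syn addition gives the racemic cis-diol, whose two centres are erased in step 4.

Step 4
Reactants: 5 rac-(1R,2S)-5-bromo-6,6-dimethoxy-4-methylcyclohept-4-ene-1,2-diol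
Product: 7 5-bromo-2-hydroxy-4-methoxy-6-methylcyclohepta-2,4,6-trien-1-one, via diketone 6 (not isolated)
Conditions: TFAA, DMSO, CH2Cl2, −78 °C; then Et3N, −78 °C → rt
Reagents that add atoms: none
Why: Swern-type oxidation with TFAA-activated DMSO (the protocol used for cis-1,2-diols in Banwell-type tropolone syntheses) gives diketone 6, which under Et3N loses methanol by E1cB from the β-ketal and enolises to the aromatic tropolone, so the surviving methoxy group marks C4 without ambiguity.

Step 5
Reactants: 7 5-bromo-2-hydroxy-4-methoxy-6-methylcyclohepta-2,4,6-trien-1-one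
Product: 8 5-bromo-6-methoxy-4-methyl-2-{[2-(trimethylsilyl)ethoxy]methoxy}cyclohepta-2,4,6-trien-1-one
Conditions: SEMCl, i-Pr2NEt, CH2Cl2, 0 °C → rt
Reagents that add atoms: 2-(trimethylsilyl)ethoxymethyl chloride (C[Si](C)(C)CCOCCl)
Why: O-alkylation of the tropolonate gives the SEM ether, drawn as the isomer that keeps the carbonyl conjugated with the C–OMe group (a vinylogous ester, needed as the acceptor in step 12); the selectivity between the two tropolone oxygens is uncertain, but the other O-regioisomer would react the same way and converge on 20.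

Step 6
Reactants: 9 1,4-bis(trimethylsilyl)buta-1,3-diyne
Product: 10 buta-1,3-diyn-1-yl(trimethyl)silane
Conditions: MeLi·LiBr (1.0 equiv), Et2O, rt; then aq. NH4Cl (product kept in solution)
Reagents that add atoms: none
Why: Nucleophilic desilylation by MeLi stops after one silicon because the resulting lithium diynide is anionic and is not attacked again; protonation gives the terminal diyne.

Step 7
Reactants: 10 buta-1,3-diyn-1-yl(trimethyl)silane; 11 methacrolein
Product: 12 (3R)-2-methyl-7-(trimethylsilyl)hept-1-ene-4,6-diyn-3-ol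
Conditions: Me2Zn, (S,S)-ProPhenol (20 mol %), Ph3P=O (40 mol %), toluene, 0 °C; then aq. NH4Cl
Reagents that add atoms: none
Why: Trost ProPhenol dinuclear-zinc asymmetric alkynylation of an α,β-unsaturated aldehyde with a 1,3-diyne; the catalyst delivers the zinc diynide to the Si face and sets the R carbinol (later C2 of the methyl-bearing pyran).

Step 8
Reactants: 12 (3R)-2-methyl-7-(trimethylsilyl)hept-1-ene-4,6-diyn-3-ol
Product: 13 (3R)-2-methylhept-1-ene-4,6-diyn-3-ol
Conditions: K2CO3 (cat.), MeOH, 0 °C (product kept in solution)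
Reagents that add atoms: none
Why: Methoxide-catalysed protodesilylation of the alkynylsilane frees the second terminal alkyne without touching the carbinol centre.

Step 9
Reactants: 13 (3R)-2-methylhept-1-ene-4,6-diyn-3-ol; 14 acrolein
Product: 15 (3R,8R)-2-methyldeca-1,9-diene-4,6-diyne-3,8-diol
Conditions: Me2Zn (excess), (S,S)-ProPhenol (20 mol %), Ph3P=O (40 mol %), toluene, 0 °C, slow addition of 14; then aq. NH4Cl
Reagents that add atoms: none
Why: A second ProPhenol alkynylation under catalyst control (the remote centre has no influence) adds the diynide to the Si face of acrolein and sets the second R carbinol (later C2 of the other pyran).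

Step 10
Reactants: 15 (3R,8R)-2-methyldeca-1,9-diene-4,6-diyne-3,8-diol
Product: 16 (3S,4E,6E,8R)-2-methyldeca-1,4,6,9-tetraene-3,8-diol
Conditions: NaAlH2(OCH2CH2OCH3)2 (Red-Al), THF, 0 °C → rt; then aq. KNaC4H4O6
Reagents that add atoms: none
Why: Alkoxide-directed trans-hydroalumination of both propargylic alkynes gives the (E,E)-diene and leaves the terminal alkenes and both stereocentres untouched (C3 changes from R to S only through CIP priorities).

Step 11
Reactants: 16 (3S,4E,6E,8R)-2-methyldeca-1,4,6,9-tetraene-3,8-diol; 8 5-bromo-6-methoxy-4-methyl-2-{[2-(trimethylsilyl)ethoxy]methoxy}cyclohepta-2,4,6-trien-1-one (2.3 equiv)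
Product: 18 (2R,3R,4E,6E,8R)-1,10-bis(7-methoxy-2-methyl-5-oxo-4-{[2-(trimethylsilyl)ethoxy]methoxy}cyclohepta-1,3,6-trien-1-yl)-2-methyldeca-4,6-diene-3,8-diol, via bis-borane 17 (not isolated)
Conditions: 9-BBN-H (4.5 equiv), THF, 0 °C → rt; then aq. K3PO4, 8, Pd(OAc)2 (10 mol %), SPhos (20 mol %), THF/DMF, 60 °C
Reagents that add atoms: none
Why: 9-BBN hydroborates only the two terminal alkenes (far faster than the internal diene), with the Still–Barrish anti preference at the 2-methylallylic alcohol setting the new methyl centre (2R,3R = anti = trans in the ring), and the resulting γ-oxido alkylboranes (homoenolate-type donors at the carbon β to the carbinol) are joined twice by B-alkyl Suzuki–Miyaura coupling to the α-bromo carbon next to the C–OMe group of 8 (an α-carbonyl position used as acceptor, an enolonium equivalent), so both carbons react with polarity opposite to the natural Michael pairing.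

Step 12
Reactants: 18 (2R,3R,4E,6E,8R)-1,10-bis(7-methoxy-2-methyl-5-oxo-4-{[2-(trimethylsilyl)ethoxy]methoxy}cyclohepta-1,3,6-trien-1-yl)-2-methyldeca-4,6-diene-3,8-diol
Product: 20 (2R,3R)-8-hydroxy-2-[(1E,3E)-4-[(2R)-8-hydroxy-5-methyl-7-oxo-2,3,4,7-tetrahydrocyclohepta[b]pyran-2-yl]buta-1,3-dien-1-yl]-3,5-dimethyl-3,4-dihydrocyclohepta[b]pyran-7(2H)-one, via bis-SEM ether 19 (not isolated)
Conditions: NaH (2.4 equiv), THF, 0 °C → rt; then Bu4NF, DMPU, 45 °C; aq. NH4Cl
Reagents that add atoms: none
Why: Each sodium alkoxide adds to the β-carbon of the adjacent vinylogous ester and expels methoxide (6-exo addition–elimination, a vinylogous transesterification that forms the ring C–O bond with retention at the carbinol carbon because its C–O bond is never broken), and fluoride then fragments the two SEM groups to release the tropolones.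

**Compound list**

1 | 2-methylanisole (1-methoxy-2-methylbenzene) | COc1ccccc1C | starting material
2 | 1-methoxy-2-methylcyclohexa-1,4-diene | COC1=C(C)CC=CC1 | intermediate
3 | 7,7-dibromo-1-methoxy-6-methylbicyclo[4.1.0]hept-3-ene (racemic, cis-fused) | CO[C@@]12CC=CC[C@]1(C)C2(Br)Br | intermediate
4 | 1-bromo-7,7-dimethoxy-2-methylcyclohepta-1,4-diene | COC1(OC)CC=CCC(C)=C1Br | intermediate
5 | rac-(1R,2S)-5-bromo-6,6-dimethoxy-4-methylcyclohept-4-ene-1,2-diol (cis-diol) | COC1(OC)C[C@H](O)[C@H](O)CC(C)=C1Br | intermediate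
6 | 5-bromo-6,6-dimethoxy-4-methylcyclohept-4-ene-1,2-dione | COC1(OC)CC(=O)C(=O)CC(C)=C1Br | intermediate
7 | 5-bromo-2-hydroxy-4-methoxy-6-methylcyclohepta-2,4,6-trien-1-one | O=C1C(O)=CC(OC)=C(Br)C(C)=C1 | intermediate
8 | 5-bromo-6-methoxy-4-methyl-2-{[2-(trimethylsilyl)ethoxy]methoxy}cyclohepta-2,4,6-trien-1-one | O=C1C=C(OC)C(Br)=C(C)C=C1OCOCC[Si](C)(C)C | intermediate
9 | 1,4-bis(trimethylsilyl)buta-1,3-diyne | C[Si](C)(C)C#CC#C[Si](C)(C)C | starting material
10 | buta-1,3-diyn-1-yl(trimethyl)silane | C[Si](C)(C)C#CC#C | intermediate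
11 | methacrolein (2-methylprop-2-enal) | CC(=C)C=O | starting material
12 | (3R)-2-methyl-7-(trimethylsilyl)hept-1-ene-4,6-diyn-3-ol | C=C(C)[C@@H](O)C#CC#C[Si](C)(C)C | intermediate
13 | (3R)-2-methylhept-1-ene-4,6-diyn-3-ol | C=C(C)[C@@H](O)C#CC#C | intermediate
14 | acrolein (prop-2-enal) | C=CC=O | starting material
15 | (3R,8R)-2-methyldeca-1,9-diene-4,6-diyne-3,8-diol | C=C(C)[C@@H](O)C#CC#C[C@H](O)C=C | intermediate
16 | (3S,4E,6E,8R)-2-methyldeca-1,4,6,9-tetraene-3,8-diol | C=C(C)[C@@H](O)/C=C/C=C/[C@H](O)C=C | intermediate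
17 | (2R,3R,4E,6E,8R)-1,10-bis(9-borabicyclo[3.3.1]nonan-9-yl)-2-methyl-3,8-bis(9-borabicyclo[3.3.1]nonan-9-yloxy)deca-4,6-diene | C[C@H](CB1C2CCCC1CCC2)[C@@H](OB1C2CCCC1CCC2)/C=C/C=C/[C@H](OB1C2CCCC1CCC2)CCB1C2CCCC1CCC2 | intermediate
18 | (2R,3R,4E,6E,8R)-1,10-bis(7-methoxy-2-methyl-5-oxo-4-{[2-(trimethylsilyl)ethoxy]methoxy}cyclohepta-1,3,6-trien-1-yl)-2-methyldeca-4,6-diene-3,8-diol | C[Si](C)(C)CCOCOC1=CC(C)=C(C[C@@H](C)[C@@H](O)/C=C/C=C/[C@H](O)CCC2=C(C)C=C(OCOCC[Si](C)(C)C)C(=O)C=C2OC)C(OC)=CC1=O | intermediate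
19 | (2R,3R)-3,5-dimethyl-2-[(1E,3E)-4-[(2R)-5-methyl-8-oxo-7-{[2-(trimethylsilyl)ethoxy]methoxy}-2,3,4,8-tetrahydrocyclohepta[b]pyran-2-yl]buta-1,3-dien-1-yl]-7-{[2-(trimethylsilyl)ethoxy]methoxy}-3,4-dihydrocyclohepta[b]pyran-8(2H)-one | CC1=C2C[C@@H](C)[C@H](/C=C/C=C/[C@H]3CCC4=C(C)C=C(OCOCC[Si](C)(C)C)C(=O)C=C4O3)OC2=CC(=O)C(OCOCC[Si](C)(C)C)=C1 | intermediate
20 | (2R,3R)-8-hydroxy-2-[(1E,3E)-4-[(2R)-8-hydroxy-5-methyl-7-oxo-2,3,4,7-tetrahydrocyclohepta[b]pyran-2-yl]buta-1,3-dien-1-yl]-3,5-dimethyl-3,4-dihydrocyclohepta[b]pyran-7(2H)-one (CNP0332980.1) | Cc1cc(=O)c(O)cc2c1C[C@@H](C)[C@H](/C=C/C=C/[C@H]1CCc3c(C)cc(=O)c(O)cc3O1)O2 | target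

**Step count and risk**

Total steps: 12. Longest linear sequence: 7 (steps 1–5, 11, 12; the branch through steps 6–10, 11, 12 is equally long).

The three steps most likely to fail:

Step 11 (double hydroboration / double B-alkyl coupling). The bromide of 8 is flanked by OMe and Me, two couplings must succeed in one molecule, and the anti selectivity has not been tested with a dienyl substituent. The fallback sets out from 16 and comes back at 18, replacing boron by zinc. Et3SiCl and imidazole give the bis(triethylsilyl) ether of 16 F1. Hydroboration with 9-BBN-H followed by iodination in the flask (I2, NaOMe) gives the primary diiodide F2 (2S,3S,8R by CIP, same spatial arrangement as 18). Zinc insertion (Zn, LiCl, THF) gives the bis(iodozinc) reagent F3. Negishi coupling of F3 with 8 (Pd(OAc)2, CPhos, THF, rt) gives the bis(triethylsilyl) ether of 18 F4, and buffered HF·pyridine (which leaves the SEM groups alone) returns 18.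

Step 12 (double ring closure and SEM removal). The alkoxide may be slow to add to the electron-rich vinylogous ester, and released methoxide can exchange with the SEM-oxy group. The fallback sets out from 18 and comes back at 19, closing the rings from the other side of the C–O bond. LiOH in aqueous THF hydrolyses the two vinylogous methyl esters to the bis(4-hydroxytropone) diol F5. Pd(PPh3)4 (5 mol %, THF, 40 °C) then ionises each dienylic carbinol, assisted by the acidic vinylogous acid, and the ring oxygen closes the six-membered ring on the π-allyl complex. Two inversions at zerovalent palladium give net retention, so 19 forms with the same configuration; Bu4NF then gives 20 as in step 12.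

Step 9 (asymmetric alkynylation of acrolein). Acrolein polymerises readily under zinc alkoxide conditions and may give low enantioselectivity. The fallback sets out from 13 and comes back at 16, using an ynal as a masked vinyl aldehyde. The same ProPhenol/Me2Zn addition of 13 to 3-(trimethylsilyl)prop-2-ynal gives (3R,8S)-2-methyl-10-(trimethylsilyl)dec-1-ene-4,6,9-triyne-3,8-diol F6. K2CO3 in MeOH gives (3R,8R)-2-methyldec-1-ene-4,6,9-triyne-3,8-diol F7. Red-Al then reduces all three propargylic alkynes in one operation (the terminal one to the vinyl group, the diyne to the (E,E)-diene) and gives 16 directly.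

**Further compounds**

F1 | step 11 | (3S,4E,6E,8R)-2-methyl-3,8-bis(triethylsilyloxy)deca-1,4,6,9-tetraene | C=C(C)[C@@H](O[Si](CC)(CC)CC)/C=C/C=C/[C@H](O[Si](CC)(CC)CC)C=C
F2 | step 11 | (2S,3S,4E,6E,8R)-1,10-diiodo-2-methyl-3,8-bis(triethylsilyloxy)deca-4,6-diene | C[C@H](CI)[C@@H](O[Si](CC)(CC)CC)/C=C/C=C/[C@H](O[Si](CC)(CC)CC)CCI
F3 | step 11 | bis(iodozinc) reagent from F2, [(4E,6E)-2-methyl-3,8-bis(triethylsilyloxy)deca-4,6-diene-1,10-diyl]bis(iodozinc), configuration as in F2 | C[C@H](C[Zn]I)[C@@H](O[Si](CC)(CC)CC)/C=C/C=C/[C@H](O[Si](CC)(CC)CC)CC[Zn]I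
F4 | step 11 | bis(triethylsilyl) ether of 18, (2R,3R,4E,6E,8R) | C[Si](C)(C)CCOCOC1=CC(C)=C(C[C@@H](C)[C@@H](O[Si](CC)(CC)CC)/C=C/C=C/[C@H](O[Si](CC)(CC)CC)CCC2=C(C)C=C(OCOCC[Si](C)(C)C)C(=O)C=C2OC)C(OC)=CC1=O
F5 | step 12 | (2R,3R,4E,6E,8R)-1,10-bis(7-hydroxy-2-methyl-5-oxo-4-{[2-(trimethylsilyl)ethoxy]methoxy}cyclohepta-1,3,6-trien-1-yl)-2-methyldeca-4,6-diene-3,8-diol | C[Si](C)(C)CCOCOC1=CC(C)=C(C[C@@H](C)[C@@H](O)/C=C/C=C/[C@H](O)CCC2=C(C)C=C(OCOCC[Si](C)(C)C)C(=O)C=C2O)C(O)=CC1=O
F6 | step 9 | (3R,8S)-2-methyl-10-(trimethylsilyl)dec-1-ene-4,6,9-triyne-3,8-diol | C=C(C)[C@@H](O)C#CC#C[C@H](O)C#C[Si](C)(C)C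
F7 | step 9 | (3R,8R)-2-methyldec-1-ene-4,6,9-triyne-3,8-diol | C=C(C)[C@@H](O)C#CC#C[C@H](O)C#C
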